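**Strategy.** The cyclohexenone is cut at C1, the heptenyl-bearing ring carbon (C2 carries CH2OH, C3 the carbinol, C4/C5 the epoxide, C6 the ketone). C1 is the only ring atom without oxygen or stereochemistry and is flanked by C6 and C2. It is therefore inserted last, as C–Br, into an enantiopure epoxycyclopentanone. Dibromocarbene adds to the C6=C2 silyl enol ether and the resulting dibromocyclopropane opens, making the C1–C6 and C1–C2 bonds and turning the five-membered ring into the 2-bromocyclohex-2-enone in one operation. The precursor is the fully silylated enol ether of a 2,3-epoxy-4-silyloxy-5-(silyloxymethyl)cyclopentanone that already carries the tiglate side chain.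

Key step: step 10

**Assumptions and design remarks**

- Compound 1 is taken as the purchasable silyl ether of (R)-4-hydroxycyclopent-2-enone; its carbinol carbon becomes C3 of the target.
- The epoxide must be syn to the C3 oxygen. Peroxide addition to a 4-silyloxy enone would go anti, and the free hydroxy enone is base-labile, so the syn relation is relayed through an allylic alcohol (steps 4–6).
- The side chain is built from an unsubstituted allyl group and a cross-metathesis, which avoids the α/γ ambiguity of a substituted allyl-metal coupling.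
- The enol ether of the precursor is tert-butyldimethylsilyl, not trimethylsilyl. It is more robust toward tert-butoxide and forms in the same operation as the CH2O-silyl ether.
- The configuration at the hydroxymethyl-bearing carbon of 12 and the face of carbene addition in 15 are inconsequential, because these carbons end up sp2; the SMILES show the expected isomers.

**Route**

Step 1
Reactants: 1 (R)-4-[(tert-butyldimethylsilyl)oxy]cyclopent-2-en-1-one
Product: 2 (R)-4-[(tert-butyldimethylsilyl)oxy]-2-iodocyclopent-2-en-1-one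
Conditions: I2, pyridine–CH2Cl2 (1:1), 0 °C → rt
Reagents that add atoms: iodine, II
Why: Johnson α-iodination of an enone (conjugate addition of pyridine, iodination of the enolate, elimination) is routine for 4-silyloxycyclopentenones and does not touch the carbinol stereocentre.

Step 2
Reactants: 2 (R)-4-[(tert-butyldimethylsilyl)oxy]-2-iodocyclopent-2-en-1-one; 3 allyltributylstannane
Product: 4 (R)-2-allyl-4-[(tert-butyldimethylsilyl)oxy]cyclopent-2-en-1-one
Conditions: Pd2(dba)3 (2.5 mol%), AsPh3 (10 mol%), CuI (10 mol%), NMP, rt → 40 °C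
Reagents that add atoms: none
Why: Stille coupling of a 2-iodoenone under ligand-accelerated, base-free conditions should install the allyl group without disturbing the β-silyloxy ketone, and the unsubstituted allyl unit leaves no regiochemical question.

Step 3
Reactants: 4 (R)-2-allyl-4-[(tert-butyldimethylsilyl)oxy]cyclopent-2-en-1-one; 5 methyl methacrylate
Product: 6 methyl (E)-4-[(3R)-3-[(tert-butyldimethylsilyl)oxy]-5-oxocyclopent-1-en-1-yl]-2-methylbut-2-enoate
Conditions: Hoveyda–Grubbs II (5 mol%), methyl methacrylate (10 equiv), CH2Cl2, 40 °C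
Reagents that add atoms: none
Why: Olefin cross-metathesis of a terminal alkene with a methacrylate should give the trisubstituted enoate in its thermodynamically preferred E geometry, while the electron-poor trisubstituted ring alkene is inert to the catalyst.

Step 4
Reactants: 6 methyl (E)-4-[(3R)-3-[(tert-butyldimethylsilyl)oxy]-5-oxocyclopent-1-en-1-yl]-2-methylbut-2-enoate
Product: 7 methyl (E)-4-[(3R,5S)-3-[(tert-butyldimethylsilyl)oxy]-5-hydroxycyclopent-1-en-1-yl]-2-methylbut-2-enoate (hydroxyl cis to the silyloxy group)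
Conditions: NaBH4, CeCl3·7H2O, MeOH, −78 °C
Reagents that add atoms: none
Why: Luche 1,2-reduction, in which hydride should attack the ring face opposite the silyloxy group so that the new carbinol (5S) is cis to it, with the conjugated ester left intact.

Step 5
Reactants: 7 methyl (E)-4-[(3R,5S)-3-[(tert-butyldimethylsilyl)oxy]-5-hydroxycyclopent-1-en-1-yl]-2-methylbut-2-enoate
Product: 8 methyl (E)-4-[(1S,2S,4R,5R)-4-[(tert-butyldimethylsilyl)oxy]-2-hydroxy-6-oxabicyclo[3.1.0]hexan-1-yl]-2-methylbut-2-enoate (epoxide oxygen, hydroxyl and silyloxy group all cis)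
Conditions: VO(acac)2 (5 mol%), t-BuOOH (decane), CH2Cl2, 0 °C → rt
Reagents that add atoms: tert-butyl hydroperoxide, CC(C)(C)OO
Why: Vanadium-catalysed hydroxyl-directed epoxidation should deliver oxygen to the ring alkene on the face of the allylic hydroxyl, hence syn to the silyloxy group, which sets both epoxide centres; the electron-poor enoate is not epoxidised.

Step 6
Reactants: 8 methyl (E)-4-[(1S,2S,4R,5R)-4-[(tert-butyldimethylsilyl)oxy]-2-hydroxy-6-oxabicyclo[3.1.0]hexan-1-yl]-2-methylbut-2-enoate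
Product: 9 methyl (E)-4-[(1R,4R,5R)-4-[(tert-butyldimethylsilyl)oxy]-2-oxo-6-oxabicyclo[3.1.0]hexan-1-yl]-2-methylbut-2-enoate
Conditions: Dess–Martin periodinane, NaHCO3, CH2Cl2, 0 °C → rt
Reagents that add atoms: none
Why: Buffered Dess–Martin oxidation should turn the epoxy alcohol into the α,β-epoxy ketone without β-elimination of the silyloxy group, removing the relay carbinol once it has done its work.

Step 7
Reactants: 9 methyl (E)-4-[(1R,4R,5R)-4-[(tert-butyldimethylsilyl)oxy]-2-oxo-6-oxabicyclo[3.1.0]hexan-1-yl]-2-methylbut-2-enoate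
Product: 10 methyl (E)-4-[(1R,4R,5R)-4-[(tert-butyldimethylsilyl)oxy]-2-[(trimethylsilyl)oxy]-6-oxabicyclo[3.1.0]hex-2-en-1-yl]-2-methylbut-2-enoate
Conditions: TMSOTf, Et3N, CH2Cl2, −78 → 0 °C; cold NaHCO3/pentane work-up, used crude
Reagents that add atoms: trimethylsilyl trifluoromethanesulfonate, C[Si](C)(C)OS(=O)(=O)C(F)(F)F
Why: Soft enolisation with silyl triflate and amine can go only toward the CH2 (the other α-carbon is the quaternary epoxide carbon) and releases no free enolate that could expel the β-silyloxy group.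

Step 8
Reactants: 10 methyl (E)-4-[(1R,4R,5R)-4-[(tert-butyldimethylsilyl)oxy]-2-[(trimethylsilyl)oxy]-6-oxabicyclo[3.1.0]hex-2-en-1-yl]-2-methylbut-2-enoate; 11 formaldehyde
Product: 12 methyl (E)-4-[(1R,3R,4R,5R)-4-[(tert-butyldimethylsilyl)oxy]-3-(hydroxymethyl)-2-oxo-6-oxabicyclo[3.1.0]hexan-1-yl]-2-methylbut-2-enoate
Conditions: aq. HCHO (37%), Yb(OTf)3 (10 mol%), THF–H2O, 0 °C → rt
Reagents that add atoms: none
Why: Lanthanide-triflate-catalysed aqueous Mukaiyama aldol (hydroxymethylation) of a silyl enol ether, with formaldehyde expected to approach anti to the neighbouring silyloxy group (3R), although this centre becomes sp2 in step 9 and either epimer serves.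

Step 9
Reactants: 12 methyl (E)-4-[(1R,3R,4R,5R)-4-[(tert-butyldimethylsilyl)oxy]-3-(hydroxymethyl)-2-oxo-6-oxabicyclo[3.1.0]hexan-1-yl]-2-methylbut-2-enoate
Product: 13 methyl (E)-4-[(1R,4R,5R)-2,4-bis[(tert-butyldimethylsilyl)oxy]-3-{[(tert-butyldimethylsilyl)oxy]methyl}-6-oxabicyclo[3.1.0]hex-2-en-1-yl]-2-methylbut-2-enoate
Conditions: TBSOTf (3 equiv), Et3N (6 equiv), CH2Cl2, −78 → 0 °C
Reagents that add atoms: tert-butyldimethylsilyl trifluoromethanesulfonate, CC(C)(C)[Si](C)(C)OS(=O)(=O)C(F)(F)F
Why: Excess silyl triflate with amine should silylate the primary alcohol and then soft-enolise the ketone, again only toward C2, giving a silyl enol ether robust enough to survive tert-butoxide in step 10 without releasing an enolate that could eliminate the C3 or CH2 silyloxy groups.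

Step 10
Reactants: 13 methyl (E)-4-[(1R,4R,5R)-2,4-bis[(tert-butyldimethylsilyl)oxy]-3-{[(tert-butyldimethylsilyl)oxy]methyl}-6-oxabicyclo[3.1.0]hex-2-en-1-yl]-2-methylbut-2-enoate; 14 bromoform
Product: 16 methyl (E)-4-[(1R,5R,6R)-3-bromo-5-[(tert-butyldimethylsilyl)oxy]-4-{[(tert-butyldimethylsilyl)oxy]methyl}-2-oxo-7-oxabicyclo[4.1.0]hept-3-en-1-yl]-2-methylbut-2-enoate, via dibromocyclopropane adduct 15 (not isolated)
Conditions: CHBr3 (3 equiv), KOt-Bu (added in portions), hexane, −30 °C → rt
Reagents that add atoms: none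
Why: Singlet dibromocarbene, made by α-elimination from bromoform, should add in a cheletropic [2+1] sense to the electron-rich tetrasubstituted C6=C2 enol ether; the strained 1-silyloxy-6,6-dibromobicyclo[3.1.0]hexane should then open by disrotatory two-electron electrocyclic cleavage of the C6–C2 bond with ionisation of the endo bromide, pushed by the silyloxy oxygen, and the 2-silyloxyallyl cation should lose silyl to tert-butoxide to give the 2-bromoenone. The closest known reaction type is the dihalocarbene ring expansion of cyclic silyl enol ethers to 2-halocycloalk-2-enones, including cyclopentanone enol ethers to 2-bromocyclohex-2-enones. No ring remains closed by the step: the transient cyclopropane is a [2+1] adduct that is cleaved again, so the net change is enlargement of the five-membered ring by the carbene carbon C1. No stereocentre is formed, the face of addition is irrelevant because C1, C2 and C6 all end sp2, and a gem-dibromide always offers an endo bromide. The step needs chemoselectivity for the enol ether over the side-chain alkene, which the electron-poor enoate secures against an electrophilic carbene, and regiochemistry, which is fixed because quaternary C5 allows only the C6=C2 enol ether. The C3–C5 triad is not at a reacting centre and should pass through unchanged.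

Step 11
Reactants: 16 methyl (E)-4-[(1R,5R,6R)-3-bromo-5-[(tert-butyldimethylsilyl)oxy]-4-{[(tert-butyldimethylsilyl)oxy]methyl}-2-oxo-7-oxabicyclo[4.1.0]hept-3-en-1-yl]-2-methylbut-2-enoate; 17 (E)-hept-1-enylboronic acid
Product: 18 methyl (E)-4-[(1R,5R,6R)-5-[(tert-butyldimethylsilyl)oxy]-4-{[(tert-butyldimethylsilyl)oxy]methyl}-3-[(E)-hept-1-en-1-yl]-2-oxo-7-oxabicyclo[4.1.0]hept-3-en-1-yl]-2-methylbut-2-enoate
Conditions: Pd(OAc)2 (5 mol%), SPhos (10 mol%), K3PO4, THF–H2O (10:1), 40 °C
Reagents that add atoms: none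
Why: Suzuki–Miyaura coupling of an activated 2-bromoenone with an alkenylboronic acid proceeds with retention of alkene geometry, a bulky biarylphosphine should cope with the tetrasubstituted bromide, and mild phosphate base should spare the epoxy ketone and the ester.

Step 12
Reactants: 18 methyl (E)-4-[(1R,5R,6R)-5-[(tert-butyldimethylsilyl)oxy]-4-{[(tert-butyldimethylsilyl)oxy]methyl}-3-[(E)-hept-1-en-1-yl]-2-oxo-7-oxabicyclo[4.1.0]hept-3-en-1-yl]-2-methylbut-2-enoate
Product: 20 (E)-4-[(1R,5R,6R)-5-[(tert-butyldimethylsilyl)oxy]-4-{[(tert-butyldimethylsilyl)oxy]methyl}-3-[(E)-hept-1-en-1-yl]-2-oxo-7-oxabicyclo[4.1.0]hept-3-en-1-yl]-2-methylbut-2-enoic acid, via trimethylstannyl ester 19 (not isolated)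
Conditions: Me3SnOH, ClCH2CH2Cl, 70 °C; then aq. HCl (0.5 M) wash
Reagents that add atoms: trimethyltin hydroxide, C[Sn](C)(C)O
Why: Tin-hydroxide-mediated cleavage of a methyl ester is a near-neutral hydrolysis that should spare the epoxy ketone and dienone, and it is run while both hydroxyls are still silylated.

Step 13
Reactants: 20 (E)-4-[(1R,5R,6R)-5-[(tert-butyldimethylsilyl)oxy]-4-{[(tert-butyldimethylsilyl)oxy]methyl}-3-[(E)-hept-1-en-1-yl]-2-oxo-7-oxabicyclo[4.1.0]hept-3-en-1-yl]-2-methylbut-2-enoic acid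
Product: 21 (E)-4-[(1R,5R,6R)-3-[(E)-hept-1-en-1-yl]-5-hydroxy-4-(hydroxymethyl)-2-oxo-7-oxabicyclo[4.1.0]hept-3-en-1-yl]-2-methylbut-2-enoic acid (target)
Conditions: HF·pyridine, pyridine–THF, 0 °C → rt
Reagents that add atoms: none
Why: Buffered HF·pyridine desilylation should remove both silyl ethers under mildly acidic conditions that an epoxy enone and a free acid tolerate, without touching any stereocentre.

**Compound list**

1 | (R)-4-[(tert-butyldimethylsilyl)oxy]cyclopent-2-en-1-one | O=C1C[C@@H](O[Si](C)(C)C(C)(C)C)C=C1 | starting material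
2 | (R)-4-[(tert-butyldimethylsilyl)oxy]-2-iodocyclopent-2-en-1-one | O=C1C[C@@H](O[Si](C)(C)C(C)(C)C)C=C1I | intermediate
3 | allyltributylstannane | C=CC[Sn](CCCC)(CCCC)CCCC | starting material
4 | (R)-2-allyl-4-[(tert-butyldimethylsilyl)oxy]cyclopent-2-en-1-one | O=C1C[C@@H](O[Si](C)(C)C(C)(C)C)C=C1CC=C | intermediate
5 | methyl methacrylate | C=C(C)C(=O)OC | starting material
6 | methyl (E)-4-[(3R)-3-[(tert-butyldimethylsilyl)oxy]-5-oxocyclopent-1-en-1-yl]-2-methylbut-2-enoate | O=C1C[C@@H](O[Si](C)(C)C(C)(C)C)C=C1C/C=C(\C)C(=O)OC | intermediate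
7 | methyl (E)-4-[(3R,5S)-3-[(tert-butyldimethylsilyl)oxy]-5-hydroxycyclopent-1-en-1-yl]-2-methylbut-2-enoate | O[C@H]1C[C@@H](O[Si](C)(C)C(C)(C)C)C=C1C/C=C(\C)C(=O)OC | intermediate
8 | methyl (E)-4-[(1S,2S,4R,5R)-4-[(tert-butyldimethylsilyl)oxy]-2-hydroxy-6-oxabicyclo[3.1.0]hexan-1-yl]-2-methylbut-2-enoate | O[C@H]1C[C@@H](O[Si](C)(C)C(C)(C)C)[C@H]2O[C@]21C/C=C(\C)C(=O)OC | intermediate
9 | methyl (E)-4-[(1R,4R,5R)-4-[(tert-butyldimethylsilyl)oxy]-2-oxo-6-oxabicyclo[3.1.0]hexan-1-yl]-2-methylbut-2-enoate | O=C1C[C@@H](O[Si](C)(C)C(C)(C)C)[C@H]2O[C@]21C/C=C(\C)C(=O)OC | intermediate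
10 | methyl (E)-4-[(1R,4R,5R)-4-[(tert-butyldimethylsilyl)oxy]-2-[(trimethylsilyl)oxy]-6-oxabicyclo[3.1.0]hex-2-en-1-yl]-2-methylbut-2-enoate | C[Si](C)(C)OC1=C[C@@H](O[Si](C)(C)C(C)(C)C)[C@H]2O[C@]21C/C=C(\C)C(=O)OC | intermediate
11 | formaldehyde | C=O | starting material
12 | methyl (E)-4-[(1R,3R,4R,5R)-4-[(tert-butyldimethylsilyl)oxy]-3-(hydroxymethyl)-2-oxo-6-oxabicyclo[3.1.0]hexan-1-yl]-2-methylbut-2-enoate | O=C1[C@H](CO)[C@@H](O[Si](C)(C)C(C)(C)C)[C@H]2O[C@]21C/C=C(\C)C(=O)OC | intermediate
13 | methyl (E)-4-[(1R,4R,5R)-2,4-bis[(tert-butyldimethylsilyl)oxy]-3-{[(tert-butyldimethylsilyl)oxy]methyl}-6-oxabicyclo[3.1.0]hex-2-en-1-yl]-2-methylbut-2-enoate (key-step precursor) | CC(C)(C)[Si](C)(C)OC1=C(CO[Si](C)(C)C(C)(C)C)[C@@H](O[Si](C)(C)C(C)(C)C)[C@H]2O[C@]21C/C=C(\C)C(=O)OC | intermediate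
14 | bromoform | BrC(Br)Br | starting material
15 | dibromocyclopropane adduct of 13 (7,7-dibromo-3-oxatricyclo[4.1.0.0^2,4]heptane core: CBr2 bridging C6 and C2, drawn for addition anti to the C3 silyloxy group) | BrC1(Br)[C@]2(CO[Si](C)(C)C(C)(C)C)[C@@H](O[Si](C)(C)C(C)(C)C)[C@H]3O[C@@]3(C/C=C(\C)C(=O)OC)[C@]12O[Si](C)(C)C(C)(C)C | intermediate
16 | methyl (E)-4-[(1R,5R,6R)-3-bromo-5-[(tert-butyldimethylsilyl)oxy]-4-{[(tert-butyldimethylsilyl)oxy]methyl}-2-oxo-7-oxabicyclo[4.1.0]hept-3-en-1-yl]-2-methylbut-2-enoate (key-step product) | BrC1=C(CO[Si](C)(C)C(C)(C)C)[C@@H](O[Si](C)(C)C(C)(C)C)[C@H]2O[C@@]2(C/C=C(\C)C(=O)OC)C1=O | intermediate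
17 | (E)-hept-1-enylboronic acid | CCCCC/C=C/B(O)O | starting material
18 | methyl (E)-4-[(1R,5R,6R)-5-[(tert-butyldimethylsilyl)oxy]-4-{[(tert-butyldimethylsilyl)oxy]methyl}-3-[(E)-hept-1-en-1-yl]-2-oxo-7-oxabicyclo[4.1.0]hept-3-en-1-yl]-2-methylbut-2-enoate | CCCCC/C=C/C1=C(CO[Si](C)(C)C(C)(C)C)[C@@H](O[Si](C)(C)C(C)(C)C)[C@H]2O[C@@]2(C/C=C(\C)C(=O)OC)C1=O | intermediate
19 | trimethylstannyl ester of acid 20 | CCCCC/C=C/C1=C(CO[Si](C)(C)C(C)(C)C)[C@@H](O[Si](C)(C)C(C)(C)C)[C@H]2O[C@@]2(C/C=C(\C)C(=O)O[Sn](C)(C)C)C1=O | intermediate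
20 | (E)-4-[(1R,5R,6R)-5-[(tert-butyldimethylsilyl)oxy]-4-{[(tert-butyldimethylsilyl)oxy]methyl}-3-[(E)-hept-1-en-1-yl]-2-oxo-7-oxabicyclo[4.1.0]hept-3-en-1-yl]-2-methylbut-2-enoic acid | CCCCC/C=C/C1=C(CO[Si](C)(C)C(C)(C)C)[C@@H](O[Si](C)(C)C(C)(C)C)[C@H]2O[C@@]2(C/C=C(\C)C(=O)O)C1=O | intermediate
21 | (E)-4-[(1R,5R,6R)-3-[(E)-hept-1-en-1-yl]-5-hydroxy-4-(hydroxymethyl)-2-oxo-7-oxabicyclo[4.1.0]hept-3-en-1-yl]-2-methylbut-2-enoic acid | CCCCC/C=C/C1=C(CO)[C@@H](O)[C@H]2O[C@@]2(C/C=C(\C)C(=O)O)C1=O | target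

**Totals**

Total step count: 13. Longest linear sequence: 13 steps, from 1 to 21; compounds 3, 5, 11, 14 and 17 are purchased.

**Steps most likely to fail**

Step 10 (carbene ring expansion). What may go wrong: tert-butoxide may cleave the enol ether, and the freed enolate would expel the C3 silyloxy group. Carbene addition to the crowded tetrasubstituted alkene may also be too slow, so that the carbene is consumed elsewhere. The fallback sets out from 13 and inserts C1 as CH, halogenating afterwards. Furukawa-type Simmons–Smith cyclopropanation (Et2Zn, CH2I2, CH2Cl2, 0 °C) would give the silyloxycyclopropane F1. FeCl3 in DMF (Ito–Saegusa oxidative opening of the internal cyclopropane bond) would give the ring-enlarged β-chloro ketone F2, a mixture at the chlorine-bearing carbon that is not purified. NaOAc in MeOH would dehydrochlorinate it to the C1-unsubstituted epoxycyclohexenone F3. Johnson-type α-iodination (I2, DMAP, pyridine–CH2Cl2) would give the C1-iodo epoxycyclohexenone F4, which takes the place of 16 in the coupling with 17 under the conditions of step 11 and comes back to the route at 18.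

Step 9 (one-pot silylation and enol ether formation). What may go wrong: the silyl triflate may ionise the allylic silyloxy groups of the forming enol ether (loss of the C3 or the CH2 oxygen) or open the epoxide, or the hindered tertiary α-hydrogen may not be removed. The fallback sets out from 12, separates the two silylations and replaces electrophile-driven enolisation by kinetic deprotonation. TBSCl and imidazole in DMF would protect the primary alcohol alone, giving the silyloxymethyl ketone F5. LiHMDS added at −78 °C to F5 in THF already containing TMSCl (in situ quench) would give the trimethylsilyl enol ether F6. F6 would be submitted to bromoform and KOt-Bu in place of 13 and comes back to the route at 16.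

Step 11 (Suzuki coupling). What may go wrong: base-induced degradation of the epoxy enone, or slow oxidative addition at the tetrasubstituted bromide with competing protodeboronation of the boronic acid. The fallback sets out from 16 and uses a base-free tin transmetalation. Stille coupling (Pd2(dba)3, AsPh3, CuI, NMP, rt → 40 °C) with (E)-tributyl(hept-1-enyl)stannane F7, made from hept-1-yne by hydrozirconation with Cp2Zr(H)Cl and quenching with Bu3SnCl, comes back to the route at 18.

**Further compounds**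

F1 | step 10 | silyloxycyclopropane from 13 (CH2 bridging C6 and C2; 3-oxatricyclo[4.1.0.0^2,4]heptane core) | C1[C@]2(CO[Si](C)(C)C(C)(C)C)[C@@H](O[Si](C)(C)C(C)(C)C)[C@H]3O[C@@]3(C/C=C(\C)C(=O)OC)[C@]12O[Si](C)(C)C(C)(C)C
F2 | step 10 | ring-enlarged β-chloro ketone (chlorine on the CH2O-silyl-bearing carbon, epimer mixture) | O=C1CC(Cl)(CO[Si](C)(C)C(C)(C)C)[C@@H](O[Si](C)(C)C(C)(C)C)[C@H]2O[C@]21C/C=C(\C)C(=O)OC
F3 | step 10 | methyl (E)-4-[(1R,5R,6R)-5-[(tert-butyldimethylsilyl)oxy]-4-{[(tert-butyldimethylsilyl)oxy]methyl}-2-oxo-7-oxabicyclo[4.1.0]hept-3-en-1-yl]-2-methylbut-2-enoate | O=C1C=C(CO[Si](C)(C)C(C)(C)C)[C@@H](O[Si](C)(C)C(C)(C)C)[C@H]2O[C@]21C/C=C(\C)C(=O)OC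
F4 | step 10 | methyl (E)-4-[(1R,5R,6R)-5-[(tert-butyldimethylsilyl)oxy]-4-{[(tert-butyldimethylsilyl)oxy]methyl}-3-iodo-2-oxo-7-oxabicyclo[4.1.0]hept-3-en-1-yl]-2-methylbut-2-enoate | IC1=C(CO[Si](C)(C)C(C)(C)C)[C@@H](O[Si](C)(C)C(C)(C)C)[C@H]2O[C@@]2(C/C=C(\C)C(=O)OC)C1=O
F5 | step 9 | methyl (E)-4-[(1R,3R,4R,5R)-4-[(tert-butyldimethylsilyl)oxy]-3-{[(tert-butyldimethylsilyl)oxy]methyl}-2-oxo-6-oxabicyclo[3.1.0]hexan-1-yl]-2-methylbut-2-enoate | O=C1[C@H](CO[Si](C)(C)C(C)(C)C)[C@@H](O[Si](C)(C)C(C)(C)C)[C@H]2O[C@]21C/C=C(\C)C(=O)OC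
F6 | step 9 | methyl (E)-4-[(1R,4R,5R)-4-[(tert-butyldimethylsilyl)oxy]-3-{[(tert-butyldimethylsilyl)oxy]methyl}-2-[(trimethylsilyl)oxy]-6-oxabicyclo[3.1.0]hex-2-en-1-yl]-2-methylbut-2-enoate | C[Si](C)(C)OC1=C(CO[Si](C)(C)C(C)(C)C)[C@@H](O[Si](C)(C)C(C)(C)C)[C@H]2O[C@]21C/C=C(\C)C(=O)OC
F7 | step 11 | (E)-tributyl(hept-1-enyl)stannane | CCCCC/C=C/[Sn](CCCC)(CCCC)CCCC
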